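**Plan**
Retrosynthesis: the enone Cα=Cβ bond is cut first (Claisen–Schmidt with 4-hydroxybenzaldehyde), then the pyran O1–C2 bond (side-chain epoxide opened by the C8a phenol), then ring A at C4a–C8a, C5–C6 and C8–C8a, with C6–C7 traced back to a Wolff shift.
Enabling feature: in ring A the oxygen-bearing C8a lies between the alkyl-bearing C4a and the acyl-bearing C8, C5 carries OMe and C6/C7 carry H. This is the 2-alkyl-3-alkoxy-6-substituted phenol pattern that a vinylketene and an alkoxyalkyne deliver in one annulation.
Forward: ring A is built first from a diazo enone (C8 carbonyl carbon masked as an acetal) and a prenylated methoxyalkyne. The acetal carbon is then raised to the acetyl group, the pyran ring is closed second, and the chalcone arm is joined last.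
Stereochemistry: the only stereocentre, C3, comes from Shi epoxidation of the prenyl alkene with the L-configured ketone catalyst. The 6-endo closure breaks only the bond at the CMe2 carbon, so C3 stays (S).

Key step: step 4

Assumption: the ortho-hydroxy acetal formed in the key step is taken to be isolable on triethylamine-washed silica, and the L-sorbose-derived enantiomer of the Shi ketone is taken as an available catalyst.

**Route**

Step 1
Reactants: 1 dimethoxyacetaldehyde (60% aqueous solution); 2 1-(triphenyl-λ5-phosphanylidene)propan-2-one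
Product: 3 (E)-5,5-dimethoxypent-3-en-2-one
Conditions: CH2Cl2/H2O, rt
Reagents that add atoms: none
Why: Wittig olefination with the stabilised acetonylidene ylide tolerates the aqueous aldehyde and should give the (E)-enone, as stabilised ylides normally do.

Step 2
Reactants: 3 (E)-5,5-dimethoxypent-3-en-2-one
Product: 5 (E)-1-diazo-5,5-dimethoxypent-3-en-2-one, via trifluoroacetyl diketone 4 (not isolated)
Conditions: LiN(SiMe3)2, THF, −78 °C; CF3CO2CH2CF3; aq NH4Cl; then MsN3, Et3N, H2O (1 equiv), MeCN, rt
Reagents that add atoms: methanesulfonyl azide, CS(=O)(=O)N=[N+]=[N-]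
Why: Kinetic enolisation at the methyl group and Claisen trifluoroacetylation give 4, which undergoes detrifluoroacetylative (Regitz-type) diazo transfer, the standard entry to α′-diazo enones; the acetal is inert to both stages.

Step 3
Reactants: 6 2-chloro-1,1-dimethoxyethane; 7 1-bromo-3-methylbut-2-ene (prenyl bromide)
Product: 9 1-methoxy-5-methylhex-4-en-1-yne, via sodium methoxyacetylide 8 (not isolated)
Conditions: NaNH2 (3 equiv), liq. NH3, −33 °C; then 7, −50 to −33 °C
Reagents that add atoms: none
Why: Amide-induced loss of methanol and HCl from the chloroacetal followed by deprotonation gives the alkoxyacetylide 8 in the flask, which is C-alkylated by the primary allylic bromide (SN2), the established one-flask synthesis of 1-alkoxyalk-1-ynes.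

Step 4
Reactants: 5 (E)-1-diazo-5,5-dimethoxypent-3-en-2-one; 9 1-methoxy-5-methylhex-4-en-1-yne
Product: 14 6-(dimethoxymethyl)-3-methoxy-2-(3-methylbut-2-en-1-yl)phenol, via vinylketene 10 (not isolated), via vinylcyclobutenone 11 (not isolated), via dienylketene 12 (not isolated), via cyclohexadienone 13 (not isolated)
Conditions: hν (254 nm, Vycor), ClCH2CH2Cl, rt, degassed; then 80 °C
Reagents that add atoms: none
Why: Irradiation expels N2 from 5, and the photochemical Wolff rearrangement (1,2-shift of the alkenyl group, which makes C6–C7) gives vinylketene 10; its ketene unit adds to ynol ether 9 in a regiospecific (2+2) cycloaddition in which the nucleophilic, prenyl-bearing alkyne carbon bonds to the ketene carbonyl carbon (C4a–C8a) and the methoxy-bearing carbon to the ketene α-carbon (C5–C6), giving 4-vinylcyclobutenone 11. On heating, 11 opens by 4π electrocyclic cleavage to dienylketene 12, and ring A then closes by a thermal disrotatory 6π electrocyclisation (C8–C8a) to cyclohexadienone 13, which tautomerises to phenol 14. The closest known reaction type is the Danheiser benzannulation in its photochemical diazo ketone form with alkoxyalkynes. No stereocentre is created, because the sp3 carbons of 11 and 13 are transient and vanish on aromatisation. The step needs regiocontrol in the cycloaddition and chemoselectivity for the alkyne over the prenyl alkene: the polarisation of the ynol ether alone places prenyl ortho and methoxy meta to the new OH with the acetal carbon at the other ortho position, and the electron-rich triple bond should outpace the unactivated trisubstituted alkene in trapping the ketene. The acetal should be inert to neutral photolysis and to 80 °C, and the untested point, loss of methanol from the ortho-hydroxy acetal, is limited by short heating and base-washed glassware and silica.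

Step 5
Reactants: 14 6-(dimethoxymethyl)-3-methoxy-2-(3-methylbut-2-en-1-yl)phenol
Product: 16 2-(benzyloxy)-4-methoxy-3-(3-methylbut-2-en-1-yl)benzaldehyde, via benzyl ether acetal 15 (not isolated)
Conditions: BnBr, K2CO3, DMF, rt; then 1 M HCl, THF, rt
Reagents that add atoms: benzyl bromide, BrCc1ccccc1; water, O
Why: Williamson etherification caps the hindered phenol under basic conditions that leave the acetal intact, and mild acid hydrolysis of the electron-rich aryl acetal then frees the aldehyde without touching the prenyl alkene.

Step 6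
Reactants: 16 2-(benzyloxy)-4-methoxy-3-(3-methylbut-2-en-1-yl)benzaldehyde
Product: 17 1-[2-(benzyloxy)-4-methoxy-3-(3-methylbut-2-en-1-yl)phenyl]ethan-1-ol (racemic)
Conditions: MeMgBr, THF, 0 °C; aq NH4Cl
Reagents that add atoms: methylmagnesium bromide, C[Mg]Br
Why: Grignard addition to the non-enolisable aryl aldehyde should give the carbinol cleanly, and its stereocentre is erased in the next step.

Step 7
Reactants: 17 1-[2-(benzyloxy)-4-methoxy-3-(3-methylbut-2-en-1-yl)phenyl]ethan-1-ol
Product: 18 1-[2-(benzyloxy)-4-methoxy-3-(3-methylbut-2-en-1-yl)phenyl]ethan-1-one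
Conditions: Dess–Martin periodinane, pyridine, CH2Cl2, 0 °C to rt
Reagents that add atoms: none
Why: Dess–Martin oxidation converts the benzylic alcohol into the aryl methyl ketone under buffered conditions that spare the prenyl alkene and the benzyl ether.

Step 8
Reactants: 18 1-[2-(benzyloxy)-4-methoxy-3-(3-methylbut-2-en-1-yl)phenyl]ethan-1-one
Product: 19 1-[2-(benzyloxy)-3-{[(2S)-3,3-dimethyloxiran-2-yl]methyl}-4-methoxyphenyl]ethan-1-one
Conditions: ent-Shi ketone (30 mol%), Oxone (2KHSO5·KHSO4·K2SO4), K2CO3, Bu4NHSO4, Na2B4O7/Na2EDTA buffer, MeCN–CH2(OMe)2–H2O, 0 °C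
Reagents that add atoms: potassium peroxymonosulfate (the oxidant of Oxone), [K+].[O-]S(=O)(=O)OO
Why: Shi asymmetric epoxidation of the trisubstituted prenyl alkene through the spiro transition state of the chiral dioxirane sets C3, the L-configured ketone (mirror image of the fructose-derived catalyst, which gives the R epoxide with this alkene type) being expected to give the (S)-epoxide, while the benzyl ether keeps a phenoxide from opening the epoxide in the basic medium.

Step 9
Reactants: 19 1-[2-(benzyloxy)-3-{[(2S)-3,3-dimethyloxiran-2-yl]methyl}-4-methoxyphenyl]ethan-1-one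
Product: 21 1-[(3S)-3-hydroxy-5-methoxy-2,2-dimethyl-3,4-dihydro-2H-chromen-8-yl]ethan-1-one, via epoxy phenol 20 (not isolated)
Conditions: H2 (1 atm), Pd/C, EtOAc, rt; filter; then CSA (10 mol%), CH2Cl2, 0 °C
Reagents that add atoms: none
Why: Hydrogenolysis frees the phenol under neutral conditions, and Brønsted acid then drives 6-endo epoxide opening at the tertiary carbon (Markovnikov-type acid-catalysed epoxide cyclisation), so the C3–O bond is never broken and the (S) configuration is carried over unchanged.

Step 10
Reactants: 21 1-[(3S)-3-hydroxy-5-methoxy-2,2-dimethyl-3,4-dihydro-2H-chromen-8-yl]ethan-1-one; 22 4-hydroxybenzaldehyde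
Product: 23 (E)-1-[(3S)-3-hydroxy-5-methoxy-2,2-dimethyl-3,4-dihydro-2H-chromen-8-yl]-3-(4-hydroxyphenyl)prop-2-en-1-one
Conditions: KOH (50% aq, excess), EtOH, rt; then dilute HCl to pH 4
Reagents that add atoms: none
Why: Claisen–Schmidt condensation of the methyl ketone enolate with the non-enolisable aldehyde and E1cB dehydration should give the (E)-enone, no flavanone can form because the former phenol oxygen is locked in the pyran ring, and excess base accommodates the free phenol of the aldehyde.

**Compound list**

1 | dimethoxyacetaldehyde (used as 60% aqueous solution) | COC(OC)C=O | starting material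
2 | 1-(triphenyl-λ5-phosphanylidene)propan-2-one | CC(=O)C=P(c1ccccc1)(c1ccccc1)c1ccccc1 | starting material
3 | (E)-5,5-dimethoxypent-3-en-2-one | COC(OC)/C=C/C(C)=O | intermediate
4 | (E)-1,1,1-trifluoro-7,7-dimethoxyhept-5-ene-2,4-dione (formed in the flask) | COC(OC)/C=C/C(=O)CC(=O)C(F)(F)F | intermediate
5 | (E)-1-diazo-5,5-dimethoxypent-3-en-2-one | COC(OC)/C=C/C(=O)C=[N+]=[N-] | intermediate
6 | 2-chloro-1,1-dimethoxyethane (chloroacetaldehyde dimethyl acetal) | COC(CCl)OC | starting material
7 | 1-bromo-3-methylbut-2-ene (prenyl bromide) | CC(C)=CCBr | starting material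
8 | sodium methoxyacetylide (formed in the flask) | [Na+].[C-]#COC | intermediate
9 | 1-methoxy-5-methylhex-4-en-1-yne | COC#CCC=C(C)C | intermediate
10 | (E)-5,5-dimethoxypenta-1,3-dien-1-one (formed in the flask) | COC(OC)/C=C/C=C=O | intermediate
11 | 4-[(E)-3,3-dimethoxyprop-1-en-1-yl]-3-methoxy-2-(3-methylbut-2-en-1-yl)cyclobut-2-en-1-one (racemic, formed in the flask) | COC(OC)/C=C/C1C(OC)=C(CC=C(C)C)C1=O | intermediate
12 | (3E,5E)-3,7,7-trimethoxy-2-(3-methylbut-2-en-1-yl)hepta-1,3,5-trien-1-one (formed in the flask) | COC(OC)/C=C/C=C(OC)\C(CC=C(C)C)=C=O | intermediate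
13 | 6-(dimethoxymethyl)-3-methoxy-2-(3-methylbut-2-en-1-yl)cyclohexa-2,4-dien-1-one (racemic, formed in the flask) | COC(OC)C1C=CC(OC)=C(CC=C(C)C)C1=O | intermediate
14 | 6-(dimethoxymethyl)-3-methoxy-2-(3-methylbut-2-en-1-yl)phenol | COC(OC)c1ccc(OC)c(CC=C(C)C)c1O | intermediate
15 | 2-(benzyloxy)-1-(dimethoxymethyl)-4-methoxy-3-(3-methylbut-2-en-1-yl)benzene (formed in the flask) | COC(OC)c1ccc(OC)c(CC=C(C)C)c1OCc1ccccc1 | intermediate
16 | 2-(benzyloxy)-4-methoxy-3-(3-methylbut-2-en-1-yl)benzaldehyde | O=Cc1ccc(OC)c(CC=C(C)C)c1OCc1ccccc1 | intermediate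
17 | 1-[2-(benzyloxy)-4-methoxy-3-(3-methylbut-2-en-1-yl)phenyl]ethan-1-ol (racemic) | CC(O)c1ccc(OC)c(CC=C(C)C)c1OCc1ccccc1 | intermediate
18 | 1-[2-(benzyloxy)-4-methoxy-3-(3-methylbut-2-en-1-yl)phenyl]ethan-1-one | CC(=O)c1ccc(OC)c(CC=C(C)C)c1OCc1ccccc1 | intermediate
19 | 1-[2-(benzyloxy)-3-{[(2S)-3,3-dimethyloxiran-2-yl]methyl}-4-methoxyphenyl]ethan-1-one | CC(=O)c1ccc(OC)c(C[C@@H]2OC2(C)C)c1OCc1ccccc1 | intermediate
20 | 1-[3-{[(2S)-3,3-dimethyloxiran-2-yl]methyl}-2-hydroxy-4-methoxyphenyl]ethan-1-one (formed in the flask) | CC(=O)c1ccc(OC)c(C[C@@H]2OC2(C)C)c1O | intermediate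
21 | 1-[(3S)-3-hydroxy-5-methoxy-2,2-dimethyl-3,4-dihydro-2H-chromen-8-yl]ethan-1-one | COc1ccc(C(C)=O)c2c1C[C@H](O)C(C)(C)O2 | intermediate
22 | 4-hydroxybenzaldehyde | O=Cc1ccc(O)cc1 | starting material
23 | (E)-1-[(3S)-3-hydroxy-5-methoxy-2,2-dimethyl-3,4-dihydro-2H-chromen-8-yl]-3-(4-hydroxyphenyl)prop-2-en-1-one | COc1ccc(C(=O)/C=C/c2ccc(O)cc2)c2c1C[C@H](O)C(C)(C)O2 | target

**Step count**
Total: 10 steps. Longest linear sequence: 9 steps (1, 2, 4, 5, 6, 7, 8, 9, 10); step 3 is the convergent branch.

**Steps most likely to fail**

Step 4. The Wolff rearrangement of the acyclic diazo enone may be inefficient because of competing E/Z photoisomerisation and carbene side reactions. In the thermal stage the ortho-hydroxy acetal may lose methanol, and the quinone methide so formed may be captured by excess alkyne. The fallback gives up the annulation and reaches the ring A pattern by electrophilic substitution; it sets out from 7 and returns at 18. Prenyl bromide 7 C-alkylates 1-(2,4-dihydroxyphenyl)ethan-1-one F1 (aq KOH, 0 °C to rt) at the position between the two hydroxyl groups to give 1-[2,4-dihydroxy-3-(3-methylbut-2-en-1-yl)phenyl]ethan-1-one F2, which is separated from its isomers. Selective methylation of the non-chelated 4-OH (Me2SO4, K2CO3, acetone) should give 1-[2-hydroxy-4-methoxy-3-(3-methylbut-2-en-1-yl)phenyl]ethan-1-one F3. Benzylation (BnBr, K2CO3, DMF) then brings the material back to the route at 18.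

Step 3. Excess amide may isomerise the skipped enyne or alkylate it a second time at the doubly activated CH2, the acetylide may attack the allylic bromide in the SN2′ sense, and ammonia may consume the bromide. The fallback generates the acetylide without amide base or amine and couples it under copper catalysis; it sets out from 7 and returns at 9. Trichloroethylene and NaOMe give (E)-1,2-dichloro-1-methoxyethene F4. Two equivalents of n-BuLi in THF at −78 °C convert F4, by elimination and chlorine–lithium exchange, into lithium methoxyacetylide F5. This is allylated by 7 in THF/DMPU with catalytic CuBr·SMe2 to give 9.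

Step 9. The phenol may close onto the secondary epoxide carbon (5-exo) in competition with the wanted 6-endo mode, and the aryl ketone may be over-reduced during hydrogenolysis. The fallback closes the pyran ring before the oxygen is introduced, so no regiochemical choice remains; it sets out from 18 and returns at 21. Chelation-assisted debenzylation of 18 (MgBr2·OEt2, toluene/Et2O) gives 1-[2-hydroxy-4-methoxy-3-(3-methylbut-2-en-1-yl)phenyl]ethan-1-one F3, the phenol already met in the first fallback. Dehydrogenative cyclisation (DDQ, benzene, 80 °C) gives 1-(5-methoxy-2,2-dimethyl-2H-chromen-8-yl)ethan-1-one F6. Jacobsen epoxidation with (S,S)-(salen)MnCl (salen = N,N′-bis(3,5-di-tert-butylsalicylidene)cyclohexane-1,2-diamine dianion) and NaOCl should give 1-[(3S,4S)-3,4-epoxy-5-methoxy-2,2-dimethyl-3,4-dihydro-2H-chromen-8-yl]ethan-1-one F7. Hydrogenolysis of its benzylic C4–O bond (H2, Pd/C, EtOAc) then gives 21.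

**Further compounds**
F1 | step 4 | 1-(2,4-dihydroxyphenyl)ethan-1-one | CC(=O)c1ccc(O)cc1O
F2 | step 4 | 1-[2,4-dihydroxy-3-(3-methylbut-2-en-1-yl)phenyl]ethan-1-one | CC(=O)c1ccc(O)c(CC=C(C)C)c1O
F3 | step 4 | 1-[2-hydroxy-4-methoxy-3-(3-methylbut-2-en-1-yl)phenyl]ethan-1-one | CC(=O)c1ccc(OC)c(CC=C(C)C)c1O
F4 | step 3 | (E)-1,2-dichloro-1-methoxyethene | CO/C(Cl)=C\Cl
F5 | step 3 | lithium methoxyacetylide | [Li+].[C-]#COC
F6 | step 9 | 1-(5-methoxy-2,2-dimethyl-2H-chromen-8-yl)ethan-1-one | COc1ccc(C(C)=O)c2c1C=CC(C)(C)O2
F7 | step 9 | 1-[(3S,4S)-3,4-epoxy-5-methoxy-2,2-dimethyl-3,4-dihydro-2H-chromen-8-yl]ethan-1-one | COc1ccc(C(C)=O)c2c1[C@@H]1O[C@@H]1C(C)(C)O2
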